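A stirred vessel of constant volume receives equal charges in violet, red and ochre; the recipes differ in what enters when.

| setting | violet | red | ochre |
|---|---|---|---|
| starting material | 5.0 mM | 5.0 mM | 5.0 mM |
| first nucleophile | 12.5 mM | 12.5 mM | 12.5 mM (fed, over 15 s) |
| second nucleophile | 4.75 mM (fed, over 15 s) | 4.75 mM | 4.75 mM |
| protic impurity | 2.50 mM | 2.50 mM | 2.50 mM |
| time | 20 s | 20 s | 20 s |
| remark | all else is in the flask from the start; the feed brings no volume worth counting | everything together at the start | all else is in the flask from the start; the feed brings no volume worth counting |

    first nucleophile + intermediate → target (k1 = 1040 M⁻¹ s⁻¹)
    starting material + protic impurity → quenched substrate (k2 = 9.02 M⁻¹ s⁻¹)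
    first nucleophile ⇌ dormant form (K3 = 0.60, k3 = 0.449 s⁻¹)
    starting material → intermediate (k4 = 0.160 s⁻¹)
    second nucleophile + intermediate → other capture product (k5 = 2910 M⁻¹ s⁻¹)
    first nucleophile + target → over-reaction product (k6 = 38.0 M⁻¹ s⁻¹)

1. the flask that comes out highest in amount of over-reaction product, in percent of the starting material charged; "all alike" if 1.5 percentage points covers them all (violet / red / ochre / all alike)
2. amount of over-reaction product at the end, in percent of the starting material charged, violet
3. amount of over-reaction product at the end, in percent of the starting material charged, red
4. amount of over-reaction product at the end, in percent of the starting material charged, ochre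

Starting material is counted by the fraction left, exp(−t/τ). Here τ, the mean birth time of the intermediate, is 5.48 s, the inverse of the summed rates of the two exits of starting material, with the impurity held at its charge. At 20 s the fraction left is 2.60%. The intermediate exit takes 87.6% of what goes, so 85.4% of the charge reaches capture.

In red, the half-lives of the intermediate by step 1 alone and by step 5 alone, the other concentrations as charged, are 0.053 s and 0.050 s, much shorter than τ, so capture is reckoned from the concentrations present at birth. In violet, dormant exchange relaxes in 0.579 s, faster than τ, so 62.5% of the first nucleophile pool is taken as free. The capture share of the first nucleophile (a selectivity) is k1[first nucleophile]/(k1[first nucleophile]+k5[second nucleophile]).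

Red, with both charges in the flask and the same free fraction, has a reckoned share of 37.0%. Violet looks nearly the same, but by τ its feed has delivered 1.73 mM, less than red's 4.75 mM, so its share, reckoned at that moment, is 61.7%. In ochre, the same count on the fed pool gives 17.7%. This reckoning therefore gives target plus over-reaction product as 52.7% in violet, 31.6% in red and 15.1% in ochre, with violet highest. In red, target's half-life by step 6 alone, with first nucleophile as charged, is 1.5 s, shorter than τ, so target is expected to pass on to over-reaction product as the sum builds.

The forecast, which differs from this reckoning by speaking of over-reaction product alone, names violet with 53%, 34% for red and 19% for ochre, from “a rough mental stepping through time”. The simulation gives 54.8% in violet, 34.5% in red and 18.9% in ochre, so violet comes out highest.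

Violet holds target plus over-reaction product at 59.3% at 20.0 s, more than the reckoned 52.7%. The neighbour of violet charged with 31 mM of first nucleophile keeps τ at 5.48 s and the same delivered amount. The free fraction of that charge, 19.4 mM, gives a reckoned share of 80.0%, hence 68.3% for the sum. That neighbour ends with 71.7% in the sum, of which over-reaction product is 71.1%.

The constants used here were drawn at random within sensible limits; no experiment stands behind them.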